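The isoflavone is cut through its pyranone C ring at O1–C8a and C4–C4a. Both bonds end on the neighbouring A-ring carbons C8a and C4a, and C4a sits next to the oxygenated C5; these two carbons therefore map onto the triple bond of a 3,5-dioxygenated benzyne. In a single operation the enolate oxygen of an α-aryl-β-hydroxyacrylate arylates on the aryne and the aryl anion that results acylates itself on the cis ester, which closes ring C with the 5,7-oxygenation in place. The precursors are a 3,5-bis(methoxymethoxy)-2-silylphenyl triflate from phloroglucinol and a Z-hydroxyacrylate that already carries the dimethoxy-prenyl B ring, made from methyl homovanillate.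

Key step: step 11

Remark: the target has no stereocentre, so no enantiomer has to be controlled; the only stereochemical element on the way is the Z geometry of the hydroxyacrylate enol/enolate, and methyl homovanillate is taken as a commercial starting material.

Step 1
Reactants: 1 phloroglucinol
Product: 2 3,5-bis(methoxymethoxy)phenol
Conditions: MOMCl (2.0 equiv), i-Pr2NEt, DMF, 0 °C to rt
Reagents that add atoms: chloromethyl methyl ether (MOMCl), COCCl
Why: Williamson-type O-alkylation of a phenol to its MOM acetal; the three hydroxyls are equivalent, so two equivalents of the chloride should give mainly the bis-ether, with the mono- and tris-ethers separable by chromatography.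

Step 2
Reactants: 2 3,5-bis(methoxymethoxy)phenol
Product: 3 3,5-bis(methoxymethoxy)phenyl N,N-diethylcarbamate
Conditions: Et2NCOCl, K2CO3, MeCN, reflux
Reagents that add atoms: N,N-diethylcarbamoyl chloride, CCN(CC)C(Cl)=O
Why: O-carbamoylation of the phenoxide (nucleophilic acyl substitution), which installs the strongest oxygen-based directing group for ortho-metalation.

Step 3
Reactants: 3 3,5-bis(methoxymethoxy)phenyl N,N-diethylcarbamate
Product: 5 3,5-bis(methoxymethoxy)-2-(trimethylsilyl)phenyl N,N-diethylcarbamate, via aryllithium 4 (not isolated)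
Conditions: s-BuLi, TMEDA, THF, −78 °C; then TMSCl, −78 °C to rt
Reagents that add atoms: chlorotrimethylsilane, C[Si](C)(C)Cl
Why: Directed ortho-metalation, in which the carbamate and its neighbouring OMOM group should cooperate to lithiate C2 in preference to C4 (flanked only by the two weaker OMOM directors), and silylation at −78 °C precedes any anionic Fries shift.

Step 4
Reactants: 5 3,5-bis(methoxymethoxy)-2-(trimethylsilyl)phenyl N,N-diethylcarbamate
Product: 7 3,5-bis(methoxymethoxy)-2-(trimethylsilyl)phenol, via lithium phenoxide 6 (not isolated)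
Conditions: LiAlH4, THF, 0 °C to reflux; then Na2SO4·10H2O; crude phenol used directly
Reagents that add atoms: none
Why: Reductive cleavage of an aryl carbamate by hydride (addition to C=O, loss of phenoxide, reduction of the formamide to the N-methylamine), to which the acetals and the aryl–silicon bond are inert, while the aprotic medium avoids protodesilylation of the electron-rich arylsilane.

Step 5
Reactants: 7 3,5-bis(methoxymethoxy)-2-(trimethylsilyl)phenol
Product: 8 3,5-bis(methoxymethoxy)-2-(trimethylsilyl)phenyl trifluoromethanesulfonate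
Conditions: Tf2O, pyridine, CH2Cl2, 0 °C
Reagents that add atoms: trifluoromethanesulfonic anhydride, O=S(=O)(OS(=O)(=O)C(F)(F)F)C(F)(F)F
Why: O-sulfonylation of the phenol, with pyridine taking up the triflic acid so that neither the MOM acetals nor the C–Si bond meet free acid.

Step 6
Reactants: 9 methyl homovanillate, 10 3-chloro-3-methylbut-1-yne
Product: 11 methyl 2-[3-methoxy-4-(2-methylbut-3-yn-2-yloxy)phenyl]acetate
Conditions: DBU, CuCl2·2H2O (cat.), MeCN, 0 °C
Reagents that add atoms: none
Why: Copper-catalysed propargylic etherification, in which the phenoxide substitutes the tertiary propargylic chloride through a copper acetylide/allenylidene, the standard entry to aryl 1,1-dimethylpropargyl ethers; the ester is untouched by DBU.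

Step 7
Reactants: 11 methyl 2-[3-methoxy-4-(2-methylbut-3-yn-2-yloxy)phenyl]acetate
Product: 12 methyl 2-[3-methoxy-4-(2-methylbut-3-en-2-yloxy)phenyl]acetate
Conditions: H2 (1 atm), Lindlar catalyst, quinoline, EtOAc, rt
Reagents that add atoms: none
Why: Lindlar semi-hydrogenation of the terminal alkyne, where the poisoned catalyst should stop at the alkene and leave the ester and the aryl ether alone.

Step 8
Reactants: 12 methyl 2-[3-methoxy-4-(2-methylbut-3-en-2-yloxy)phenyl]acetate
Product: 14 methyl 2-[4-hydroxy-3-methoxy-5-(3-methylbut-2-enyl)phenyl]acetate, via cyclohexadienone 13 (not isolated)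
Conditions: PhNEt2, 150 °C
Reagents that add atoms: none
Why: Aromatic Claisen rearrangement ([3,3]-sigmatropic shift with allyl inversion) delivers the prenyl group to C5, the only free ortho position, and tautomerisation of the dienone restores the phenol, while the basic solvent guards the ortho-prenylphenol against acid-induced chroman formation.

Step 9
Reactants: 14 methyl 2-[4-hydroxy-3-methoxy-5-(3-methylbut-2-enyl)phenyl]acetate
Product: 15 methyl 2-[3,4-dimethoxy-5-(3-methylbut-2-enyl)phenyl]acetate
Conditions: MeI, K2CO3, acetone, reflux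
Reagents that add atoms: iodomethane, CI
Why: Williamson O-methylation of the phenol; carbonate is too weak to deprotonate the arylacetate α-CH2, so no C-methylation is expected.

Step 10
Reactants: 15 methyl 2-[3,4-dimethoxy-5-(3-methylbut-2-enyl)phenyl]acetate, 16 methyl formate
Product: 18 methyl (Z)-2-[3,4-dimethoxy-5-(3-methylbut-2-enyl)phenyl]-3-hydroxyacrylate, via sodium enolate 17 (not isolated)
Conditions: NaH, THF, 0 °C to rt; then cold 1 M HCl
Reagents that add atoms: none
Why: Crossed Claisen condensation (C-formylation) of the arylacetate enolate with the non-enolisable formate, driven by formation of the stabilised enolate, and cold acidification should give the hydrogen-bonded Z enol.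

Step 11
Reactants: 8 3,5-bis(methoxymethoxy)-2-(trimethylsilyl)phenyl trifluoromethanesulfonate, 18 methyl (Z)-2-[3,4-dimethoxy-5-(3-methylbut-2-enyl)phenyl]-3-hydroxyacrylate
Product: 23 5,7-bis(methoxymethoxy)-3-[3,4-dimethoxy-5-(3-methylbut-2-enyl)phenyl]chromen-4-one, via caesium enolate 19 (not isolated), via aryne 20 (not isolated), via aryl caesium 21 (not isolated), via tetrahedral alkoxide 22 (not isolated)
Conditions: CsF (4 equiv), THF, 65 °C, sealed tube
Reagents that add atoms: none
Why: Proposed new method: CsF triggers 1,2-elimination of Me3SiF and triflate from 8 to release aryne 20 and converts enol 18 into the Z enolate 19; 19 should add through its formyl-derived oxygen at the aryne carbon meta to the flanking OMOM group, which leaves aryl anion 21 with its charge ortho to that group, and 21 attacks the cis ester to give alkoxide 22, which collapses to the chromone with loss of methoxide. The closest known reaction type is the fluoride-induced annulation of arynes with salicylate esters to xanthones, where O-arylation is likewise followed by attack of the aryl anion on the ester. The pyranone ring closes by a 6-exo-trig acyl substitution that forms C4–C4a after O1–C8a, and no stereocentre is created. The step needs O- and not C-arylation of the ambident enolate, which the fully substituted, hindered α-carbon and the high charge density on oxygen in the caesium enolate should favour, and a single aryne regiochemistry, which the inductive distortion of the triple bond by the adjacent alkoxy group secures. It also needs the ester to stay cis to the new aryl ether, which the U-shaped ion pair of the enolate in weakly polar THF should provide, and a low stationary aryne concentration (sparingly soluble CsF) so that proton transfer to 21 or an ene reaction at the prenyl group cannot compete. Nothing in the flask is acidic or reducing, so the acetals, the methyl ethers and the prenyl alkene should come through unchanged.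

Step 12
Reactants: 23 5,7-bis(methoxymethoxy)-3-[3,4-dimethoxy-5-(3-methylbut-2-enyl)phenyl]chromen-4-one
Product: 24 piscerythrinetin, 5,7-dihydroxy-3-[3,4-dimethoxy-5-(3-methylbut-2-enyl)phenyl]chromen-4-one
Conditions: 3 M aq. HCl, MeOH, 45 °C
Reagents that add atoms: none
Why: Acid-catalysed methanolysis of the two MOM acetals (acetal exchange), under which the aryl methyl ethers are stable and the prenyl group, which has no ortho hydroxyl to trap a cation, should survive.

Compound list
1 | phloroglucinol | Oc1cc(O)cc(O)c1 | starting material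
2 | 3,5-bis(methoxymethoxy)phenol | COCOc1cc(O)cc(OCOC)c1 | intermediate
3 | 3,5-bis(methoxymethoxy)phenyl N,N-diethylcarbamate | CCN(CC)C(=O)Oc1cc(OCOC)cc(OCOC)c1 | intermediate
4 | [2-(diethylcarbamoyloxy)-4,6-bis(methoxymethoxy)phenyl]lithium (not isolated) | [Li]c1c(OC(=O)N(CC)CC)cc(OCOC)cc1OCOC | intermediate
5 | 3,5-bis(methoxymethoxy)-2-(trimethylsilyl)phenyl N,N-diethylcarbamate | CCN(CC)C(=O)Oc1cc(OCOC)cc(OCOC)c1[Si](C)(C)C | intermediate
6 | lithium 3,5-bis(methoxymethoxy)-2-(trimethylsilyl)phenoxide (not isolated; aluminium-bound in step 4, written as its simplest salt) | [Li+].[O-]c1cc(OCOC)cc(OCOC)c1[Si](C)(C)C | intermediate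
7 | 3,5-bis(methoxymethoxy)-2-(trimethylsilyl)phenol | COCOc1cc(O)c([Si](C)(C)C)c(OCOC)c1 | intermediate
8 | 3,5-bis(methoxymethoxy)-2-(trimethylsilyl)phenyl trifluoromethanesulfonate | COCOc1cc(OCOC)c([Si](C)(C)C)c(OS(=O)(=O)C(F)(F)F)c1 | intermediate
9 | methyl homovanillate, methyl 2-(4-hydroxy-3-methoxyphenyl)acetate | COC(=O)Cc1ccc(O)c(OC)c1 | starting material
10 | 3-chloro-3-methylbut-1-yne | CC(C)(Cl)C#C | starting material
11 | methyl 2-[3-methoxy-4-(2-methylbut-3-yn-2-yloxy)phenyl]acetate | COC(=O)Cc1ccc(OC(C)(C)C#C)c(OC)c1 | intermediate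
12 | methyl 2-[3-methoxy-4-(2-methylbut-3-en-2-yloxy)phenyl]acetate | COC(=O)Cc1ccc(OC(C)(C)C=C)c(OC)c1 | intermediate
13 | methyl 2-[5-methoxy-3-(3-methylbut-2-enyl)-4-oxocyclohexa-1,5-dien-1-yl]acetate (racemic, not isolated) | COC(=O)CC1=CC(CC=C(C)C)C(=O)C(OC)=C1 | intermediate
14 | methyl 2-[4-hydroxy-3-methoxy-5-(3-methylbut-2-enyl)phenyl]acetate | COC(=O)Cc1cc(OC)c(O)c(CC=C(C)C)c1 | intermediate
15 | methyl 2-[3,4-dimethoxy-5-(3-methylbut-2-enyl)phenyl]acetate | COC(=O)Cc1cc(OC)c(OC)c(CC=C(C)C)c1 | intermediate
16 | methyl formate | COC=O | starting material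
17 | sodium (Z)-2-[3,4-dimethoxy-5-(3-methylbut-2-enyl)phenyl]-3-methoxy-3-oxoprop-1-en-1-olate (not isolated) | COC(=O)/C(=C\[O-])c1cc(OC)c(OC)c(CC=C(C)C)c1.[Na+] | intermediate
18 | methyl (Z)-2-[3,4-dimethoxy-5-(3-methylbut-2-enyl)phenyl]-3-hydroxyacrylate | COC(=O)/C(=C\O)c1cc(OC)c(OC)c(CC=C(C)C)c1 | intermediate
19 | caesium (Z)-2-[3,4-dimethoxy-5-(3-methylbut-2-enyl)phenyl]-3-methoxy-3-oxoprop-1-en-1-olate (not isolated) | COC(=O)/C(=C\[O-])c1cc(OC)c(OC)c(CC=C(C)C)c1.[Cs+] | intermediate
20 | 3,5-bis(methoxymethoxy)benzyne, 1,2-didehydro-3,5-bis(methoxymethoxy)benzene (not isolated) | COCOC1=CC#CC(OCOC)=C1 | intermediate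
21 | methyl (Z)-3-[2-caesio-3,5-bis(methoxymethoxy)phenoxy]-2-[3,4-dimethoxy-5-(3-methylbut-2-enyl)phenyl]acrylate (not isolated) | COC(=O)/C(=C\Oc1cc(OCOC)cc(OCOC)[c-]1)c1cc(OC)c(OC)c(CC=C(C)C)c1.[Cs+] | intermediate
22 | caesium 4-methoxy-5,7-bis(methoxymethoxy)-3-[3,4-dimethoxy-5-(3-methylbut-2-enyl)phenyl]-4H-chromen-4-olate (racemic, not isolated) | COC1([O-])C(c2cc(OC)c(OC)c(CC=C(C)C)c2)=COc2cc(OCOC)cc(OCOC)c21.[Cs+] | intermediate
23 | 5,7-bis(methoxymethoxy)-3-[3,4-dimethoxy-5-(3-methylbut-2-enyl)phenyl]chromen-4-one | COCOc1cc(OCOC)c2c(c1)occ(-c1cc(OC)c(OC)c(CC=C(C)C)c1)c2=O | intermediate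
24 | piscerythrinetin, 5,7-dihydroxy-3-[3,4-dimethoxy-5-(3-methylbut-2-enyl)phenyl]chromen-4-one (achiral) | COc1cc(-c2coc3cc(O)cc(O)c3c2=O)cc(CC=C(C)C)c1OC | target

Total step count: 12.
Longest linear sequence: 7 steps (steps 6–10, then 11 and 12; the branch through steps 1–5 is equally long).

Steps most likely to fail

Step 11. The enolate may arylate at carbon and then shift an acyl group (net insertion into the C–CHO bond). The aryl anion may also be protonated before it reaches the ester, or arylation may occur on the extended enolate so that ring closure is geometrically impossible. The fallback sets out from ester 15 and triflate 8 and comes back at 23, using known chemistry throughout. Hydrolysis of 15 (LiOH, THF–H2O) should give 2-[3,4-dimethoxy-5-(3-methylbut-2-enyl)phenyl]acetic acid F1. Heated with 8 and CsF in THF at 125 °C, the carboxylate can only react at oxygen and should add to aryne 20 with the same regiochemistry. The aryl anion then takes over the acyl group, a known insertion of an aryne into the C–O bond of a carboxylic acid by a Fries-type acyl shift. This should give 1-[2-hydroxy-4,6-bis(methoxymethoxy)phenyl]-2-[3,4-dimethoxy-5-(3-methylbut-2-enyl)phenyl]ethanone F2. Condensation with DMF dimethyl acetal (toluene, 90 °C) should give (E)-3-(dimethylamino)-1-[2-hydroxy-4,6-bis(methoxymethoxy)phenyl]-2-[3,4-dimethoxy-5-(3-methylbut-2-enyl)phenyl]prop-2-en-1-one F3. F3 cyclises with loss of dimethylamine to 23, the classical deoxybenzoin closure of isoflavones.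

Step 3. Metalation may take place competitively at C4 between the two acetal oxygens, or the lithiated carbamate may undergo 1,3-carbamoyl migration before it is silylated. The fallback sets out from phenol 2 and comes back at triflate 8, replacing steps 2–5 by a halogen–metal exchange and retro-Brook sequence. Ortho-selective bromination (NBS, cat. i-Pr2NH, CH2Cl2, −78 to 0 °C) should give 2-bromo-3,5-bis(methoxymethoxy)phenol F4. Silylation with hexamethyldisilazane (THF, 65 °C) should give (2-bromo-3,5-bis(methoxymethoxy)phenoxy)trimethylsilane F5. n-BuLi (THF, −100 to −78 °C) exchanges bromine to give [2,4-bis(methoxymethoxy)-6-(trimethylsilyloxy)phenyl]lithium F6, whose silyl group shifts from oxygen to carbon to give phenoxide 6. Tf2O added to the same flask should then give 8.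

Step 6. Substitution at the tertiary propargylic carbon may stall or lose HCl to the enyne, and the semi-hydrogenation that follows may over-reduce. The fallback sets out from phenol 9 and comes back at allyl ether 12, skipping steps 6 and 7. It is a Tsuji–Trost decarboxylative allylic etherification with tert-butyl 2-methylbut-3-en-2-yl carbonate F7 (from 2-methylbut-3-en-2-ol, n-BuLi and Boc2O), Pd(PPh3)4 (cat.), THF, 0 °C. Under kinetic control the phenoxide should attack the more substituted terminus of the π-allyl palladium and give the tertiary ether 12 directly.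

Further compounds
F1 | step 11 | 2-[3,4-dimethoxy-5-(3-methylbut-2-enyl)phenyl]acetic acid | OC(=O)Cc1cc(OC)c(OC)c(CC=C(C)C)c1
F2 | step 11 | 1-[2-hydroxy-4,6-bis(methoxymethoxy)phenyl]-2-[3,4-dimethoxy-5-(3-methylbut-2-enyl)phenyl]ethanone | COCOc1cc(O)c(C(=O)Cc2cc(OC)c(OC)c(CC=C(C)C)c2)c(OCOC)c1
F3 | step 11 | (E)-3-(dimethylamino)-1-[2-hydroxy-4,6-bis(methoxymethoxy)phenyl]-2-[3,4-dimethoxy-5-(3-methylbut-2-enyl)phenyl]prop-2-en-1-one | COCOc1cc(O)c(C(=O)/C(=C/N(C)C)c2cc(OC)c(OC)c(CC=C(C)C)c2)c(OCOC)c1
F4 | step 3 | 2-bromo-3,5-bis(methoxymethoxy)phenol | COCOc1cc(O)c(Br)c(OCOC)c1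
F5 | step 3 | (2-bromo-3,5-bis(methoxymethoxy)phenoxy)trimethylsilane | COCOc1cc(O[Si](C)(C)C)c(Br)c(OCOC)c1
F6 | step 3 | [2,4-bis(methoxymethoxy)-6-(trimethylsilyloxy)phenyl]lithium | [Li]c1c(O[Si](C)(C)C)cc(OCOC)cc1OCOC
F7 | step 6 | tert-butyl 2-methylbut-3-en-2-yl carbonate | C=CC(C)(C)OC(=O)OC(C)(C)C
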